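**Retrosynthetic overview**
- The target is reached by desilylation of its C10 silyl ether, which comes from palmitoylation of the free ring hydroxyl of a 3-hydroxyoxolane.
- The oxolane, the only ring, is formed last in the skeleton assembly: the C9 hydroxyl of a chlorodiol displaces the C6 chloride (5-exo, inversion).
- The chlorodiol comes from 1,3-syn reduction of a β-hydroxy ketone, itself made by an anti-selective lithium-enolate aldol of a C12 methyl ketone with (R)-2-chloroheptanal (C7–C8 bond).
- The methyl ketone comes from undec-10-enoyl chloride by Evans–Davis α-hydroxylation (sets C10), Weinreb amide formation, silylation and MeMgBr addition.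
- (R)-2-Chloroheptanal comes from heptanal by organocatalytic α-chlorination.

Assumption: locants C1–C19 in the comments are those of the nonadec-18-ene chain (ring oxygen on C6 and C9, ester on C7, free hydroxyl on C10; target = 6S,7S,9R,10R); n-BuLi, NaN(SiMe3)2, LiN(iPr)2 and MeMgBr are used as purchased solutions.

**Route**

Step 1
Reactants: 1 (4R)-4-benzyl-1,3-oxazolidin-2-one; 2 undec-10-enoyl chloride
Product: 4 (4R)-4-benzyl-3-(undec-10-enoyl)-1,3-oxazolidin-2-one, via lithium oxazolidinide 3 (not isolated)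
Conditions: n-BuLi, THF, −78 °C; then 2, −78 → 0 °C
Reagents that add atoms: none
Why: N-acylation of the lithiated auxiliary by the acid chloride (nucleophilic acyl substitution) is fast and clean, and no stereocentre is formed.

Step 2
Reactants: 4 (4R)-4-benzyl-3-(undec-10-enoyl)-1,3-oxazolidin-2-one
Product: 6 (4R)-4-benzyl-3-[(2R)-2-hydroxyundec-10-enoyl]-1,3-oxazolidin-2-one, via sodium Z-enolate 5 (not isolated)
Conditions: NaN(SiMe3)2, THF, −78 °C; 2-(phenylsulfonyl)-3-phenyloxaziridine, −78 °C; AcOH quench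
Reagents that add atoms: 2-(phenylsulfonyl)-3-phenyloxaziridine (Davis oxaziridine), O=S(=O)(c1ccccc1)N1OC1c1ccccc1
Why: Evans–Davis asymmetric enolate hydroxylation: the chelated Z-enolate is oxidised on the face opposite the benzyl group, which for the (4R)-auxiliary gives the 2R alcohol (future C10) in high dr, and the terminal alkene is inert.

Step 3
Reactants: 6 (4R)-4-benzyl-3-[(2R)-2-hydroxyundec-10-enoyl]-1,3-oxazolidin-2-one
Product: 7 (2R)-2-hydroxy-N-methoxy-N-methylundec-10-enamide
Conditions: MeNHOMe·HCl, AlMe3, CH2Cl2, −10 °C → rt; 1 M HCl work-up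
Reagents that add atoms: N,O-dimethylhydroxylamine hydrochloride, CNOC.Cl
Why: Weinreb transamination of the imide by the aluminium amide; the aluminium alkoxide of the free α-hydroxyl directs attack to the exocyclic carbonyl, the auxiliary is released and C10 is untouched.

Step 4
Reactants: 7 (2R)-2-hydroxy-N-methoxy-N-methylundec-10-enamide
Product: 8 (2R)-2-{[tert-butyl(dimethyl)silyl]oxy}-N-methoxy-N-methylundec-10-enamide
Conditions: TBSCl, imidazole, DMF, rt
Reagents that add atoms: tert-butyl(chloro)dimethylsilane (TBSCl), CC(C)(C)[Si](C)(C)Cl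
Why: Standard O-silylation of a secondary alcohol; the non-chelating silyl ether later supports Felkin–Anh control in step 8 and is stable through to step 11.

Step 5
Reactants: 8 (2R)-2-{[tert-butyl(dimethyl)silyl]oxy}-N-methoxy-N-methylundec-10-enamide
Product: 10 (3R)-3-{[tert-butyl(dimethyl)silyl]oxy}dodec-11-en-2-one, via magnesium hemiaminal 9 (not isolated)
Conditions: MeMgBr, THF, 0 °C; then 1 M HCl, 0 °C
Reagents that add atoms: methylmagnesium bromide, C[Mg]Br
Why: Weinreb ketone synthesis: the chelated tetrahedral adduct collapses only on work-up, so a single methyl addition gives the ketone without epimerising C10.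

Step 6
Reactants: 11 heptanal
Product: 12 (2R)-2-chloroheptanal
Conditions: (5R)-5-benzyl-2,2,3-trimethylimidazolidin-4-one·CF3CO2H (5 mol%), 2,3,4,5,6,6-hexachlorocyclohexa-2,4-dien-1-one, acetone, −30 °C; pentane extraction, used at once
Reagents that add atoms: 2,3,4,5,6,6-hexachlorocyclohexa-2,4-dien-1-one, O=C1C(Cl)=C(Cl)C(Cl)=C(Cl)C1(Cl)Cl
Why: Enamine-organocatalytic α-chlorination: the E-enamine is chlorinated on the face not shielded by the catalyst's benzyl group, which by this shielding model gives the 2R aldehyde (future C6) from the (5R)-catalyst.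

Step 7
Reactants: 10 (3R)-3-{[tert-butyl(dimethyl)silyl]oxy}dodec-11-en-2-one; 12 (2R)-2-chloroheptanal
Product: 14 (6R,7S,10R)-10-{[tert-butyl(dimethyl)silyl]oxy}-6-chloro-7-hydroxynonadec-18-en-9-one, via lithium enolate 13 (not isolated)
Conditions: LiN(iPr)2, THF, −78 °C; then 12, −78 °C, 30 min; AcOH quench at −78 °C
Reagents that add atoms: none
Why: Intermolecular lithium-enolate aldol addition: the kinetic methyl-side enolate adds to the α-chloroaldehyde through the Cornforth (polar Felkin–Anh) transition state, giving the 6,7-anti chlorohydrin and so the 7S carbinol, while C6 and C10 are carried through at −78 °C.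

Step 8
Reactants: 14 (6R,7S,10R)-10-{[tert-butyl(dimethyl)silyl]oxy}-6-chloro-7-hydroxynonadec-18-en-9-one
Product: 16 (6R,7S,9R,10R)-10-{[tert-butyl(dimethyl)silyl]oxy}-6-chlorononadec-18-ene-7,9-diol, via diethylborinate chelate 15 (not isolated)
Conditions: Et2BOMe, THF/MeOH 4:1, −78 °C; NaBH4, −78 °C; AcOH, then MeOH co-evaporation
Reagents that add atoms: none
Why: Narasaka–Prasad reduction: hydride adds axially to the six-membered boron chelate to give the 7,9-syn diol (9R), reinforced by Felkin–Anh control from the C10 silyloxy group (9,10-syn); the non-basic work-up keeps the chlorohydrin from closing to an epoxide.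

Step 9
Reactants: 16 (6R,7S,9R,10R)-10-{[tert-butyl(dimethyl)silyl]oxy}-6-chlorononadec-18-ene-7,9-diol
Product: 17 (2S,3S,5R)-5-[(1R)-1-{[tert-butyl(dimethyl)silyl]oxy}dec-9-en-1-yl]-2-pentyloxolan-3-ol
Conditions: AgOSO2CF3, Ag2O, THF, rt → 50 °C
Reagents that add atoms: none
Why: Silver-assisted intramolecular etherification (5-exo-tet SN2): the C9 hydroxyl displaces the activated C6 chloride with inversion (6R → 6S), giving the 2,5-trans, 2,3-cis oxolane, and Ag2O buffers the acid so the silyl ether survives.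

Step 10
Reactants: 17 (2S,3S,5R)-5-[(1R)-1-{[tert-butyl(dimethyl)silyl]oxy}dec-9-en-1-yl]-2-pentyloxolan-3-ol; 18 hexadecanoyl chloride
Product: 19 (2S,3S,5R)-5-[(1R)-1-{[tert-butyl(dimethyl)silyl]oxy}dec-9-en-1-yl]-2-pentyloxolan-3-yl hexadecanoate
Conditions: pyridine, 4-(dimethylamino)pyridine (cat.), CH2Cl2, 0 °C → rt
Reagents that add atoms: none
Why: Nucleophile-catalysed esterification of the only free hydroxyl (C7) with the acid chloride, with retention at the carbinol carbon.

Step 11
Reactants: 19 (2S,3S,5R)-5-[(1R)-1-{[tert-butyl(dimethyl)silyl]oxy}dec-9-en-1-yl]-2-pentyloxolan-3-yl hexadecanoate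
Product: 20 (2S,3S,5R)-5-[(1R)-1-hydroxydec-9-en-1-yl]-2-pentyloxolan-3-yl hexadecanoate
Conditions: HF·pyridine, pyridine/THF, 0 °C → rt
Reagents that add atoms: none
Why: Fluoride-mediated desilylation under buffered, non-basic conditions frees the C10 hydroxyl without cleaving or migrating the ester (the two oxygens are 1,4-related) and without touching the alkene.

**Compound list**

1 | (4R)-4-benzyl-1,3-oxazolidin-2-one | O=C1N[C@H](Cc2ccccc2)CO1 | starting material
2 | undec-10-enoyl chloride | C=CCCCCCCCCC(=O)Cl | starting material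
3 | lithium (4R)-4-benzyl-2-oxo-1,3-oxazolidin-3-ide (not isolated) | [Li+].O=C1[N-][C@H](Cc2ccccc2)CO1 | intermediate
4 | (4R)-4-benzyl-3-(undec-10-enoyl)-1,3-oxazolidin-2-one | C=CCCCCCCCCC(=O)N1[C@H](Cc2ccccc2)COC1=O | intermediate
5 | sodium (Z)-enolate of 4 (not isolated) | [Na+].C=CCCCCCCC/C=C(\[O-])N1[C@H](Cc2ccccc2)COC1=O | intermediate
6 | (4R)-4-benzyl-3-[(2R)-2-hydroxyundec-10-enoyl]-1,3-oxazolidin-2-one | C=CCCCCCCC[C@@H](O)C(=O)N1[C@H](Cc2ccccc2)COC1=O | intermediate
7 | (2R)-2-hydroxy-N-methoxy-N-methylundec-10-enamide | C=CCCCCCCC[C@@H](O)C(=O)N(C)OC | intermediate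
8 | (2R)-2-{[tert-butyl(dimethyl)silyl]oxy}-N-methoxy-N-methylundec-10-enamide | C=CCCCCCCC[C@@H](O[Si](C)(C)C(C)(C)C)C(=O)N(C)OC | intermediate
9 | bromomagnesium hemiaminal from 8 and MeMgBr (not isolated; hemiaminal carbon undefined) | C=CCCCCCCC[C@@H](O[Si](C)(C)C(C)(C)C)C(C)(O[Mg]Br)N(C)OC | intermediate
10 | (3R)-3-{[tert-butyl(dimethyl)silyl]oxy}dodec-11-en-2-one | C=CCCCCCCC[C@@H](O[Si](C)(C)C(C)(C)C)C(C)=O | intermediate
11 | heptanal | CCCCCCC=O | starting material
12 | (2R)-2-chloroheptanal | CCCCC[C@@H](Cl)C=O | intermediate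
13 | lithium (3R)-3-{[tert-butyl(dimethyl)silyl]oxy}dodeca-1,11-dien-2-olate (not isolated) | [Li+].C=CCCCCCCC[C@@H](O[Si](C)(C)C(C)(C)C)C(=C)[O-] | intermediate
14 | (6R,7S,10R)-10-{[tert-butyl(dimethyl)silyl]oxy}-6-chloro-7-hydroxynonadec-18-en-9-one | C=CCCCCCCC[C@@H](O[Si](C)(C)C(C)(C)C)C(=O)C[C@H](O)[C@H](Cl)CCCCC | intermediate
15 | 7-O-diethylborinate chelate of 14 (not isolated) | C=CCCCCCCC[C@@H](O[Si](C)(C)C(C)(C)C)C(=O)C[C@H](OB(CC)CC)[C@H](Cl)CCCCC | intermediate
16 | (6R,7S,9R,10R)-10-{[tert-butyl(dimethyl)silyl]oxy}-6-chlorononadec-18-ene-7,9-diol | C=CCCCCCCC[C@@H](O[Si](C)(C)C(C)(C)C)[C@H](O)C[C@H](O)[C@H](Cl)CCCCC | intermediate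
17 | (2S,3S,5R)-5-[(1R)-1-{[tert-butyl(dimethyl)silyl]oxy}dec-9-en-1-yl]-2-pentyloxolan-3-ol | C=CCCCCCCC[C@@H](O[Si](C)(C)C(C)(C)C)[C@H]1C[C@H](O)[C@H](CCCCC)O1 | intermediate
18 | hexadecanoyl chloride (palmitoyl chloride) | CCCCCCCCCCCCCCCC(=O)Cl | starting material
19 | (2S,3S,5R)-5-[(1R)-1-{[tert-butyl(dimethyl)silyl]oxy}dec-9-en-1-yl]-2-pentyloxolan-3-yl hexadecanoate | C=CCCCCCCC[C@@H](O[Si](C)(C)C(C)(C)C)[C@H]1C[C@H](OC(=O)CCCCCCCCCCCCCCC)[C@H](CCCCC)O1 | intermediate
20 | (2S,3S,5R)-5-[(1R)-1-hydroxydec-9-en-1-yl]-2-pentyloxolan-3-yl hexadecanoate (CNP0186581.1) | C=CCCCCCCC[C@@H](O)[C@H]1C[C@H](OC(=O)CCCCCCCCCCCCCCC)[C@H](CCCCC)O1 | target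

**Totals**
Total step count: 11. Longest linear sequence: 10 steps (steps 1–5, then 7–11); step 6 is the one-step side branch.

**Three steps most likely to fail, with fallbacks**

Step 6 (α-chlorination). The risks are a lower ee than needed, racemisation of 12 on handling, and the catalyst sense, which rests on a shielding model; ee and sense are checked on a NaBH4-reduced aliquot. The fallback replaces asymmetric catalysis by resolution through the C10 stereocentre. It sets out from 11: N-chlorosuccinimide with catalytic DL-proline (CH2Cl2, 0 °C) gives racemic 2-chloroheptanal F1. F1 is used in excess in the aldol with enolate 13 under the step 7 conditions. Because 10 is a single enantiomer, the two anti adducts are diastereomers; chromatography removes (6S,7R,10R)-10-{[tert-butyl(dimethyl)silyl]oxy}-6-chloro-7-hydroxynonadec-18-en-9-one F2, and the route is rejoined at 14.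

Step 7 (aldol). The risks are enolate equilibration toward C10, base-induced loss or racemisation of the chloroaldehyde, and insufficient anti selectivity. The fallback sets out from 10: LiN(iPr)2 and Me3SiCl (THF, −78 °C) give the isolated methyl-side enol silane (3R)-3-{[tert-butyl(dimethyl)silyl]oxy}-2-[(trimethylsilyl)oxy]dodeca-1,11-diene F3. A BF3·OEt2-mediated Mukaiyama aldol addition of F3 to 12 (CH2Cl2, −78 °C) proceeds through an open transition state with no strong base present and gives the same 6,7-anti adduct, coming back at 14.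

Step 9 (ring closure). The risks are epoxide formation through the C7 hydroxyl, silyl loss and incomplete conversion. The fallback gives up the chloride and closes the ring on an alkene, which also bypasses 12.
- It sets out from 10: the boron aldol with (+)-Ipc2BCl/Et3N (Et2O, −78 °C) and (E)-hept-2-enal gives (5E,7S,10R)-10-{[tert-butyl(dimethyl)silyl]oxy}-7-hydroxynonadeca-5,18-dien-9-one F4. I could not fix from memory which Ipc2BCl antipode gives 7S, so the C7 configuration is confirmed by Mosher analysis and the other antipode is used if needed.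
- Et2BOMe/NaBH4 reduction as in step 8 gives (5E,7S,9R,10R)-10-{[tert-butyl(dimethyl)silyl]oxy}nonadeca-5,18-diene-7,9-diol F5.
- I2/NaHCO3 (MeCN, 0 °C) effects 5-exo iodoetherification, cis-selective with respect to the allylic hydroxyl and anti across the E-alkene, to give (2R,3S,5R)-5-[(1R)-1-{[tert-butyl(dimethyl)silyl]oxy}dec-9-en-1-yl]-2-[(1S)-1-iodopentyl]oxolan-3-ol F6. Competing 6-endo closure is the main uncertainty here.
- Bu3SnH/AIBN (toluene, 80 °C) removes the iodine, and the route comes back at 17.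

**Further compounds**
F1 | step 6 | racemic 2-chloroheptanal | CCCCCC(Cl)C=O
F2 | step 6 | (6S,7R,10R)-10-{[tert-butyl(dimethyl)silyl]oxy}-6-chloro-7-hydroxynonadec-18-en-9-one | C=CCCCCCCC[C@@H](O[Si](C)(C)C(C)(C)C)C(=O)C[C@@H](O)[C@@H](Cl)CCCCC
F3 | step 7 | (3R)-3-{[tert-butyl(dimethyl)silyl]oxy}-2-[(trimethylsilyl)oxy]dodeca-1,11-diene | C=CCCCCCCC[C@@H](O[Si](C)(C)C(C)(C)C)C(=C)O[Si](C)(C)C
F4 | step 9 | (5E,7S,10R)-10-{[tert-butyl(dimethyl)silyl]oxy}-7-hydroxynonadeca-5,18-dien-9-one | C=CCCCCCCC[C@@H](O[Si](C)(C)C(C)(C)C)C(=O)C[C@H](O)/C=C/CCCC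
F5 | step 9 | (5E,7S,9R,10R)-10-{[tert-butyl(dimethyl)silyl]oxy}nonadeca-5,18-diene-7,9-diol | C=CCCCCCCC[C@@H](O[Si](C)(C)C(C)(C)C)[C@H](O)C[C@H](O)/C=C/CCCC
F6 | step 9 | (2R,3S,5R)-5-[(1R)-1-{[tert-butyl(dimethyl)silyl]oxy}dec-9-en-1-yl]-2-[(1S)-1-iodopentyl]oxolan-3-ol | C=CCCCCCCC[C@@H](O[Si](C)(C)C(C)(C)C)[C@H]1C[C@H](O)[C@H]([C@@H](I)CCCC)O1
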